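**Retrosynthetic overview**
1. Pyran ring B sits on the half that carries the stereocentre and is formed last. Its O–C(CH3)2 bond is opened by retro-oxa-6π to an ortho-quinone methide, which comes from an ortho-allylphenol plus prenal.
2. The benzylic C–C bond, its (S) centre and the E-alkene are traced back by a retro-aromatic Claisen to an (S)-aryl 1-(chromenyl)but-2-enyl ether. The carbon stereocentre thus derives from a C–O stereocentre.
3. The key disconnection is the aryl C–O bond of that ether, giving an (S)-allylic alcohol and 1-fluoro-3,5-dimethoxybenzene. The carbinol oxygen ends up as the oxygen of pyran ring B.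
4. The (S)-alcohol comes from a catalytic asymmetric (E)-propenylzinc addition to 5,7-dimethoxy-2,2-dimethylchromene-8-carbaldehyde.
5. Pyran ring A (styryl half) is formed first by an O-propargylation/propargyl Claisen cascade on 2-hydroxy-4,6-dimethoxybenzaldehyde. Both benzene rings are bought.

Assumption: the [C@H] centre of the given SMILES is read as (S) (aryl > alkenyl > methyl > H), and Cy2BH is taken as a purchased or separately pre-made reagent.

**Step 1**
Reactants: 1 2-hydroxy-4,6-dimethoxybenzaldehyde; 2 3-chloro-3-methylbut-1-yne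
Product: 4 5,7-dimethoxy-2,2-dimethyl-2H-chromene-8-carbaldehyde, via propargyl ether 3 (not isolated)
Conditions: 2 (1.5 equiv), K2CO3 (2 equiv), KI (10 mol %), CuI (5 mol %), DMF, 65 °C, 16 h; filter under N2, then 140 °C, 6 h
Reagents that add atoms: none
Why: Copper-assisted Williamson-type O-alkylation of the phenoxide by the tertiary propargylic chloride is followed on heating by the aromatic propargyl Claisen rearrangement, [1,5]-H shift and oxa-6π electrocyclisation; the other ortho carbon carries the formyl group, so the pyran can only close onto the single free ortho CH, which fixes the 5,7-dimethoxy-8-formyl pattern (no stereocentre is formed).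

**Step 2**
Reactants: 4 5,7-dimethoxy-2,2-dimethyl-2H-chromene-8-carbaldehyde; 5 propyne
Product: 8 (1S,2E)-1-(5,7-dimethoxy-2,2-dimethyl-2H-chromen-8-yl)but-2-en-1-ol, via alkenylborane 6 (not isolated), via alkenylzinc 7 (not isolated)
Conditions: 5 (excess), Cy2BH (1.5 equiv), toluene, 0 °C to rt; Et2Zn (1.6 equiv), −78 °C; (−)-MIB [(2S)-3-exo-morpholinoisoborneol, 5 mol %], then 4, −10 to 0 °C; pH 7 buffer
Reagents that add atoms: none
Why: This is a catalytic asymmetric alkenylzinc addition (Oppolzer type) in which syn-hydroboration of propyne fixes the E geometry, boron-to-zinc exchange gives the alkenylzinc, and the zinc aminoalkoxide of (−)-MIB delivers it to the Si face of the aldehyde (the same sense as its dialkylzinc additions to aryl aldehydes), which sets the (S)-carbinol centre.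

**Step 3**
Reactants: 8 (1S,2E)-1-(5,7-dimethoxy-2,2-dimethyl-2H-chromen-8-yl)but-2-en-1-ol; 9 1-fluoro-3,5-dimethoxybenzene
Product: 11 2-[(2S,3E)-4-(5,7-dimethoxy-2,2-dimethyl-2H-chromen-8-yl)but-3-en-2-yl]-3,5-dimethoxyphenol, via aryl allyl ether 10 (not isolated)
Conditions: KH (2.2 equiv), 18-crown-6 (1.1 equiv), THF, 0 °C, argon; 9 (5 equiv, excess recovered), 65 °C, 12–24 h; aq NH4Cl
Reagents that add atoms: none
Why: Proposed new method: a one-flask, transition-metal-free aryl C–O coupling/aromatic Claisen relay in which the crown-separated potassium alkoxide of 8 displaces fluoride from the non-activated but inductively assisted (two meta OMe groups) fluoroarene 9 by a concerted SNAr that does not touch the carbinol stereocentre; the ether 10, whose breaking C–O bond is flanked by a trialkoxyaryl donor, then undergoes a strongly accelerated suprafacial chair-type [3,3] shift at the same temperature with the chromenyl group equatorial, so that the (S) C–O centre is relayed into the (S) C–C centre and the E-alkene, while the second equivalent of KH holds the product as a phenoxide that is inert to 9 and cannot quench unreacted alkoxide; the closest known reaction types are SNAr etherification of hindered potassium alkoxides with aryl fluorides, thermal aromatic Claisen rearrangement with 1,3-chirality transfer, and the domino copper-catalysed C–O coupling/Claisen of allylic alcohols with vinyl iodides.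

**Step 4**
Reactants: 11 2-[(2S,3E)-4-(5,7-dimethoxy-2,2-dimethyl-2H-chromen-8-yl)but-3-en-2-yl]-3,5-dimethoxyphenol; 12 3-methylbut-2-enal (prenal)
Product: 14 8,8'-[(1E,3S)-but-1-ene-1,3-diyl]bis(5,7-dimethoxy-2,2-dimethyl-2H-chromene), via ortho-quinone methide 13 (not isolated)
Conditions: 12 (3 equiv), ethylenediammonium diacetate (EDDA, 20 mol %), toluene, 110 °C, 12 h
Reagents that add atoms: none
Why: Amine-salt-catalysed Knoevenagel-type condensation of prenal at the only free ortho carbon gives the ortho-quinone methide, whose oxa-6π electrocyclisation forms the O–C(CH3)2 bond of pyran ring B, and the buffered medium without strong acid leaves the electron-rich styrene and the benzylic (S) centre untouched.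

**Compound list**
1 | 2-hydroxy-4,6-dimethoxybenzaldehyde | O=Cc1c(O)cc(OC)cc1OC | starting material
2 | 3-chloro-3-methylbut-1-yne | C#CC(C)(C)Cl | starting material
3 | 2,4-dimethoxy-6-[(2-methylbut-3-yn-2-yl)oxy]benzaldehyde | O=Cc1c(OC(C)(C)C#C)cc(OC)cc1OC | intermediate
4 | 5,7-dimethoxy-2,2-dimethyl-2H-chromene-8-carbaldehyde | COc1cc(OC)c(C=O)c2c1C=CC(C)(C)O2 | intermediate
5 | propyne | CC#C | starting material
6 | (E)-dicyclohexyl(prop-1-en-1-yl)borane | C/C=C/B(C1CCCCC1)C1CCCCC1 | intermediate
7 | (E)-ethyl(prop-1-en-1-yl)zinc | C/C=C/[Zn]CC | intermediate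
8 | (1S,2E)-1-(5,7-dimethoxy-2,2-dimethyl-2H-chromen-8-yl)but-2-en-1-ol | C/C=C/[C@H](O)c1c(OC)cc(OC)c2c1OC(C)(C)C=C2 | intermediate
9 | 1-fluoro-3,5-dimethoxybenzene | COc1cc(F)cc(OC)c1 | starting material
10 | 8-[(1S,2E)-1-(3,5-dimethoxyphenoxy)but-2-en-1-yl]-5,7-dimethoxy-2,2-dimethyl-2H-chromene | C/C=C/[C@H](Oc1cc(OC)cc(OC)c1)c1c(OC)cc(OC)c2c1OC(C)(C)C=C2 | intermediate
11 | 2-[(2S,3E)-4-(5,7-dimethoxy-2,2-dimethyl-2H-chromen-8-yl)but-3-en-2-yl]-3,5-dimethoxyphenol | COc1cc(OC)c(/C=C/[C@H](C)c2c(O)cc(OC)cc2OC)c2c1C=CC(C)(C)O2 | intermediate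
12 | 3-methylbut-2-enal (prenal) | CC(C)=CC=O | starting material
13 | (6Z)-2-[(2S,3E)-4-(5,7-dimethoxy-2,2-dimethyl-2H-chromen-8-yl)but-3-en-2-yl]-3,5-dimethoxy-6-(3-methylbut-2-en-1-ylidene)cyclohexa-2,4-dien-1-one | COc1cc(OC)c(/C=C/[C@H](C)C2=C(OC)C=C(OC)/C(=C/C=C(C)C)C2=O)c2c1C=CC(C)(C)O2 | intermediate
14 | 8,8'-[(1E,3S)-but-1-ene-1,3-diyl]bis(5,7-dimethoxy-2,2-dimethyl-2H-chromene) (CNP0198894.2) | COc1cc(OC)c(/C=C/[C@H](C)c2c(OC)cc(OC)c3c2OC(C)(C)C=C3)c2c1C=CC(C)(C)O2 | target

**Step count:** 4 steps in total. The longest linear sequence is 4 steps (1 → 4 → 8 → 11 → 14).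

**Steps most likely to fail**

Step 3 (the proposed new step). The non-activated fluoroarene may react too slowly with the hindered alkoxide. Partial heterolysis of the very labile C–O bond of 10 could also erode the enantiomeric purity, although ion-pair collapse would still give the constitution of 11. The fallback uses known chemistry only, sets out from 8 and comes back to the route at 13. Compound 8 is deprotonated with NaH in THF at 0 °C and treated with commercial 2-fluoro-4,6-dimethoxybenzaldehyde. This classical carbonyl-activated SNAr runs at or below room temperature and gives the isolated ortho-formyl aryl allyl ether F1. A separate thermal aromatic Claisen rearrangement in toluene (60–90 °C) onto the only free ortho carbon gives the salicylaldehyde F2. Addition of 2-methylprop-1-enylmagnesium bromide (2.5 equiv, THF, 0 °C) gives the ortho-hydroxybenzylic alcohol F3. This loses water on warming in toluene and delivers the same ortho-quinone methide 13, which closes to 14. In this variant the formyl group activates the C–O coupling, blocks one ortho site and supplies C-4 of pyran ring B. Compounds 11 and 12 and step 4 are bypassed, for five steps in all.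

Step 2. The 2,6-dioxygenated, electron-rich aldehyde is hindered and can chelate zinc, so rate and ee may fall. The fallback sets out from 4 and comes back at 8, replacing catalyst-controlled C–C formation by reagent-controlled ketone reduction. CH3C≡CMgBr in THF gives the racemic propargylic alcohol F4, and MnO2 in CH2Cl2 gives the ynone F5. The (R)-Me-CBS oxazaborolidine with BH3·SMe2 (aryl as the large group, alkynyl as the small group) gives the (S)-propargylic alcohol F6. Trans-hydroalumination with NaAlH2(OCH2CH2OMe)2 in THF followed by protonolysis gives 8.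

Step 1. The hydrogen-bonded, ortho-formyl phenol is a poor nucleophile for a tertiary propargylic chloride, and the telescoped heating may cost material. The fallback sets out from 12 and comes back at 4, reversing the order of ring formation and formylation. Commercial 3,5-dimethoxyphenol and 12 with EDDA (10 mol %) in refluxing toluene give 5,7-dimethoxy-2,2-dimethyl-2H-chromene F7. Vilsmeier–Haack formylation (POCl3, DMF, 0 °C to rt, then aq NaOAc) attacks mainly the less hindered C-8 to give 4. The minor 6-carbaldehyde isomer F8 is removed by chromatography.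

**Further compounds**
F1 | step 3 | 2-{[(1S,2E)-1-(5,7-dimethoxy-2,2-dimethyl-2H-chromen-8-yl)but-2-en-1-yl]oxy}-4,6-dimethoxybenzaldehyde | C/C=C/[C@H](Oc1cc(OC)cc(OC)c1C=O)c1c(OC)cc(OC)c2c1OC(C)(C)C=C2
F2 | step 3 | 3-[(2S,3E)-4-(5,7-dimethoxy-2,2-dimethyl-2H-chromen-8-yl)but-3-en-2-yl]-2-hydroxy-4,6-dimethoxybenzaldehyde | COc1cc(OC)c(/C=C/[C@H](C)c2c(O)c(C=O)c(OC)cc2OC)c2c1C=CC(C)(C)O2
F3 | step 3 | 2-[(2S,3E)-4-(5,7-dimethoxy-2,2-dimethyl-2H-chromen-8-yl)but-3-en-2-yl]-6-(1-hydroxy-3-methylbut-2-en-1-yl)-3,5-dimethoxyphenol (mixture of carbinol epimers) | COc1cc(OC)c(/C=C/[C@H](C)c2c(O)c(C(O)C=C(C)C)c(OC)cc2OC)c2c1C=CC(C)(C)O2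
F4 | step 2 | rac-1-(5,7-dimethoxy-2,2-dimethyl-2H-chromen-8-yl)but-2-yn-1-ol | CC#CC(O)c1c(OC)cc(OC)c2c1OC(C)(C)C=C2
F5 | step 2 | 1-(5,7-dimethoxy-2,2-dimethyl-2H-chromen-8-yl)but-2-yn-1-one | CC#CC(=O)c1c(OC)cc(OC)c2c1OC(C)(C)C=C2
F6 | step 2 | (1S)-1-(5,7-dimethoxy-2,2-dimethyl-2H-chromen-8-yl)but-2-yn-1-ol | CC#C[C@H](O)c1c(OC)cc(OC)c2c1OC(C)(C)C=C2
F7 | step 1 | 5,7-dimethoxy-2,2-dimethyl-2H-chromene | COc1cc(OC)c2c(c1)OC(C)(C)C=C2
F8 | step 1 | 5,7-dimethoxy-2,2-dimethyl-2H-chromene-6-carbaldehyde | COc1cc2OC(C)(C)C=Cc2c(OC)c1C=O
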